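**Strategy.** The macrocycle is cut at the bond between ring A carbon C1 and the benzylic carbinol carbon C7. Ring A carries hydrogen at C2 and C6, so a C1 iodide is sterically open, and C7 sits beside the aryloxy-bearing stereocentre C8, which can direct attack on a C7 aldehyde. A CrCl2/NiCl2-mediated aryl addition therefore forms the C1–C7 bond, closes the 21-membered ring and sets C7 in one operation. Its precursor is a linear seco compound: a 5-aryloxy-3-methoxy-4-silyloxy iodoarene, joined through an E-cinnamoyl amide to serotonin, whose 5-oxygen bears an (S)-3-silyloxy-1-oxopropan-2-yl (aldehyde) terminus.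

Key step: step 13

Remark: C7, C8 and C9 denote the carbinol carbon bonded to ring A, the aryloxy-bearing methine and the hydroxymethyl carbon. Read from the SMILES, the target is 7R,8S, with the C7 hydroxyl and the C8 aryloxy group anti (erythro). The iodine is placed on o-vanillin at the outset, where its position is unambiguous, and the phenol is masked as a 4-methoxybenzyl ether so that no hydrogenolysis is needed later. The aldehyde that enters the key step is configurationally labile at C8 and is meant to be used without chromatography.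

**Step 1**
Reactants: 1 o-vanillin (2-hydroxy-3-methoxybenzaldehyde)
Product: 2 2-hydroxy-5-iodo-3-methoxybenzaldehyde
Conditions: ICl (1.05 equiv.), AcOH, rt
Reagents that add atoms: iodine monochloride, SMILES ICl
Why: Electrophilic aromatic iodination, in which the free phenol (para) and the aldehyde (meta) direct to the same carbon, the future ring A C1, while both positions ortho to the hydroxyl are already substituted.

**Step 2**
Reactants: 2 2-hydroxy-5-iodo-3-methoxybenzaldehyde
Product: 3 5-iodo-3-methoxy-2-[(4-methoxybenzyl)oxy]benzaldehyde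
Conditions: PMBCl, K2CO3, Bu4NI (cat.), DMF, 60 °C
Reagents that add atoms: 4-methoxybenzyl chloride, SMILES COc1ccc(CCl)cc1
Why: Williamson ether synthesis on the phenoxide; the 4-methoxybenzyl ether withstands peracid and hot carbonate and is later removed by acid, which the aryl iodide tolerates.

**Step 3**
Reactants: 3 5-iodo-3-methoxy-2-[(4-methoxybenzyl)oxy]benzaldehyde
Product: 5 5-iodo-3-methoxy-2-[(4-methoxybenzyl)oxy]phenol, via aryl formate 4 (not isolated)
Conditions: mCPBA, CH2Cl2, 0 °C → rt; aq. Na2S2O3 wash; then K2CO3 (cat.), MeOH, rt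
Reagents that add atoms: 3-chloroperoxybenzoic acid, SMILES O=C(OO)c1cccc(Cl)c1
Why: Baeyer–Villiger (Dakin-type) oxidation in which the electron-rich 2,3-dialkoxyaryl group migrates, followed by methanolysis of the formate; the thiosulfate wash should return any iodine-oxidised arene to the aryl iodide.

**Step 4**
Reactants: 5 5-iodo-3-methoxy-2-[(4-methoxybenzyl)oxy]phenol; 6 4-fluorobenzaldehyde
Product: 7 4-{5-iodo-3-methoxy-2-[(4-methoxybenzyl)oxy]phenoxy}benzaldehyde
Conditions: K2CO3, DMF, 110 °C
Reagents that add atoms: none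
Why: Nucleophilic aromatic substitution (SNAr) of the fluoride para to the formyl group by the phenoxide; an aryl iodide is inert to carbonate when no transition metal is present.

**Step 5**
Reactants: 7 4-{5-iodo-3-methoxy-2-[(4-methoxybenzyl)oxy]phenoxy}benzaldehyde
Product: 8 4-(2-hydroxy-5-iodo-3-methoxyphenoxy)benzaldehyde
Conditions: TFA, pentamethylbenzene, CH2Cl2, 0 °C → rt
Reagents that add atoms: none
Why: Acidolysis of the 4-methoxybenzyl aryl ether, with pentamethylbenzene trapping the benzylic cation by Friedel–Crafts alkylation so that ring A is not re-alkylated; aldehyde, diaryl ether and aryl iodide are stable to the acid.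

**Step 6**
Reactants: 8 4-(2-hydroxy-5-iodo-3-methoxyphenoxy)benzaldehyde
Product: 9 4-{5-iodo-3-methoxy-2-[(triisopropylsilyl)oxy]phenoxy}benzaldehyde
Conditions: TIPSCl, imidazole, DMAP (cat.), DMF, 40 °C
Reagents that add atoms: triisopropylsilyl chloride, SMILES CC(C)[Si](Cl)(C(C)C)C(C)C
Why: Silyl ether formation on the phenol; the bulky triisopropylsilyl group between two ortho substituents should survive amine bases, Mitsunobu and hydride conditions and leave with fluoride at the end.

**Step 7**
Reactants: 9 4-{5-iodo-3-methoxy-2-[(triisopropylsilyl)oxy]phenoxy}benzaldehyde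
Product: 11 (E)-3-(4-{5-iodo-3-methoxy-2-[(triisopropylsilyl)oxy]phenoxy}phenyl)acrylic acid, via arylidenemalonic acid 10 (not isolated)
Conditions: malonic acid, pyridine, piperidine (cat.), 80 °C
Reagents that add atoms: malonic acid, SMILES OC(=O)CC(=O)O
Why: Knoevenagel condensation with Doebner decarboxylation, which should give the E acid because carbon dioxide is lost from the arrangement that places aryl and carboxyl groups trans.

**Step 8**
Reactants: 11 (E)-3-(4-{5-iodo-3-methoxy-2-[(triisopropylsilyl)oxy]phenoxy}phenyl)acrylic acid; 12 serotonin hydrochloride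
Product: 14 (E)-N-[2-(5-hydroxy-1H-indol-3-yl)ethyl]-3-(4-{5-iodo-3-methoxy-2-[(triisopropylsilyl)oxy]phenoxy}phenyl)acrylamide, via benzotriazolyl ester 13 (not isolated)
Conditions: EDC·HCl, HOBt, iPr2NEt, DMF, 0 °C → rt
Reagents that add atoms: none
Why: Carbodiimide amide coupling through the hydroxybenzotriazole active ester, which acylates the primary amine much faster than the indole nitrogen or the serotonin phenol.

**Step 9**
Reactants: 15 methyl (R)-2,2-dimethyl-1,3-dioxolane-4-carboxylate
Product: 16 methyl (R)-2,3-dihydroxypropanoate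
Conditions: TsOH·H2O (cat.), MeOH, rt
Reagents that add atoms: none
Why: Acid-catalysed transacetalisation (acetonide methanolysis) that does not involve the stereocentre, so the R configuration is carried over.

**Step 10**
Reactants: 16 methyl (R)-2,3-dihydroxypropanoate
Product: 17 methyl (R)-3-[(tert-butyldimethylsilyl)oxy]-2-hydroxypropanoate
Conditions: TBSCl (1.05 equiv.), imidazole, CH2Cl2, 0 °C
Reagents that add atoms: tert-butyldimethylsilyl chloride, SMILES CC(C)(C)[Si](C)(C)Cl
Why: Selective silylation of the primary hydroxyl, which is less hindered and more nucleophilic than the secondary hydroxyl next to the ester.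

**Step 11**
Reactants: 14 (E)-N-[2-(5-hydroxy-1H-indol-3-yl)ethyl]-3-(4-{5-iodo-3-methoxy-2-[(triisopropylsilyl)oxy]phenoxy}phenyl)acrylamide; 17 methyl (R)-3-[(tert-butyldimethylsilyl)oxy]-2-hydroxypropanoate
Product: 18 methyl (S)-3-[(tert-butyldimethylsilyl)oxy]-2-[(3-{2-[(E)-3-(4-{5-iodo-3-methoxy-2-[(triisopropylsilyl)oxy]phenoxy}phenyl)acrylamido]ethyl}-1H-indol-5-yl)oxy]propanoate
Conditions: PPh3, DIAD, THF, 0 °C → rt
Reagents that add atoms: none
Why: Mitsunobu etherification, in which the indol-5-ol (the only group acidic enough to take part) displaces the phosphonium-activated secondary hydroxyl in an SN2 step with inversion, so the R carbinol becomes the S aryl ether that is C8.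

**Step 12**
Reactants: 18 methyl (S)-2-aryloxy-3-silyloxypropanoate as named in step 11
Product: 20 (E)-N-{2-[5-({(S)-1-[(tert-butyldimethylsilyl)oxy]-3-oxopropan-2-yl}oxy)-1H-indol-3-yl]ethyl}-3-(4-{5-iodo-3-methoxy-2-[(triisopropylsilyl)oxy]phenoxy}phenyl)acrylamide, via aluminium hemiacetal 19 (not isolated)
Conditions: iBu2AlH (3.5 equiv.), CH2Cl2, −78 °C; MeOH, then aq. KNaC4H4O6 (potassium sodium tartrate); used crude
Reagents that add atoms: none
Why: Partial reduction of an ester to the aldehyde; the α-aryloxy ester is activated, its tetrahedral aluminium hemiacetal is held by the α-oxygen at −78 °C and collapses only on work-up, and the amide and indole N–H groups merely consume hydride.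

**Step 13**
Reactants: 20 seco iodo aldehyde (S at C8) as named in step 12
Product: 22 (7R,8S)-macrocycle in which ring A C1 is bonded to C7 and which carries a free C7 hydroxyl, the C9 tert-butyldimethylsilyl ether, the ring A triisopropylsilyl ether and the E alkene, via arylchromium dichloride 21 (not isolated)
Conditions: CrCl2 (15 equiv.), NiCl2 (1 mol% of the CrCl2), degassed DMF–THF (3:1), 25 °C, slow addition of 20 to a final 2 mM; aq. ethylenediamine work-up
Reagents that add atoms: none
Why: Nozaki–Hiyama–Kishi reaction: CrCl2 reduces NiCl2 to zerovalent nickel, which inserts into the ring A C1–I bond, the aryl group is passed on to trivalent chromium to give arylchromium 21, and 21 adds across the C7 aldehyde to leave a chromium alkoxide that is protonated on work-up. The closest known reaction type is the nickel-catalysed, chromium-mediated addition of aryl and alkenyl iodides to aldehydes, including its intramolecular use for large rings. The 21-membered ring closes in a 21-exo-trig 1,2-addition, which slow addition at high dilution and the stiff E-cinnamamide, diaryl ether and indole segments should favour over oligomerisation. The new C7 stereocentre is set under control of C8 by the polar Felkin–Anh arrangement, in which the C8–OAr bond lies anti to the incoming aryl group and the aryl passes the C8 hydrogen, which leads to the 7R (anti, erythro) carbinol; the poorly donating aryloxy oxygen and the bulky C9 silyl ether leave little room for a chelate that would give the 7S epimer. The step needs chemoselectivity for the C–I bond and the aldehyde, secured by the low basicity and aldehyde preference of the arylchromium, which should leave the amide, the indole N–H, the cinnamoyl alkene and both silyl ethers alone, while the hydrogens at C2 and C6 keep the nucleophilic carbon unhindered. The neutral medium should keep the α-aryloxy aldehyde from epimerising at C8 and from losing the β-silyloxy group.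

**Step 14**
Reactants: 22 (7R,8S)-macrocycle with both silyl ethers
Product: 23 CNP0276372.1, the (7R,8S)-macrocycle with free C7 hydroxyl, C9 hydroxyl and ring A phenol
Conditions: Bu4NF (3 equiv.), AcOH (3 equiv.), THF, 0 °C → rt
Reagents that add atoms: none
Why: Fluoride-induced desilylation of the primary silyl ether and the aryl silyl ether; buffering with acetic acid should keep the liberated 4-hydroxybenzylic alcohol from ionising to a quinone methide, so C7 and C8 are untouched.

**Compound list**

1 | o-vanillin (2-hydroxy-3-methoxybenzaldehyde) | COc1cccc(C=O)c1O | starting material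
2 | 2-hydroxy-5-iodo-3-methoxybenzaldehyde | COc1cc(I)cc(C=O)c1O | intermediate
3 | 5-iodo-3-methoxy-2-[(4-methoxybenzyl)oxy]benzaldehyde | COc1cc(I)cc(C=O)c1OCc1ccc(OC)cc1 | intermediate
4 | 5-iodo-3-methoxy-2-[(4-methoxybenzyl)oxy]phenyl formate | COc1cc(I)cc(OC=O)c1OCc1ccc(OC)cc1 | intermediate
5 | 5-iodo-3-methoxy-2-[(4-methoxybenzyl)oxy]phenol | COc1cc(I)cc(O)c1OCc1ccc(OC)cc1 | intermediate
6 | 4-fluorobenzaldehyde | O=Cc1ccc(F)cc1 | starting material
7 | 4-{5-iodo-3-methoxy-2-[(4-methoxybenzyl)oxy]phenoxy}benzaldehyde | COc1cc(I)cc(Oc2ccc(C=O)cc2)c1OCc1ccc(OC)cc1 | intermediate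
8 | 4-(2-hydroxy-5-iodo-3-methoxyphenoxy)benzaldehyde | COc1cc(I)cc(Oc2ccc(C=O)cc2)c1O | intermediate
9 | 4-{5-iodo-3-methoxy-2-[(triisopropylsilyl)oxy]phenoxy}benzaldehyde | COc1cc(I)cc(Oc2ccc(C=O)cc2)c1O[Si](C(C)C)(C(C)C)C(C)C | intermediate
10 | 2-(4-{5-iodo-3-methoxy-2-[(triisopropylsilyl)oxy]phenoxy}benzylidene)malonic acid | COc1cc(I)cc(Oc2ccc(C=C(C(=O)O)C(=O)O)cc2)c1O[Si](C(C)C)(C(C)C)C(C)C | intermediate
11 | (E)-3-(4-{5-iodo-3-methoxy-2-[(triisopropylsilyl)oxy]phenoxy}phenyl)acrylic acid | COc1cc(I)cc(Oc2ccc(/C=C/C(=O)O)cc2)c1O[Si](C(C)C)(C(C)C)C(C)C | intermediate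
12 | serotonin hydrochloride | NCCc1c[nH]c2ccc(O)cc12.Cl | starting material
13 | 1H-benzotriazol-1-yl ester of acid 11 | COc1cc(I)cc(Oc2ccc(/C=C/C(=O)On3nnc4ccccc43)cc2)c1O[Si](C(C)C)(C(C)C)C(C)C | intermediate
14 | (E)-N-[2-(5-hydroxy-1H-indol-3-yl)ethyl]-3-(4-{5-iodo-3-methoxy-2-[(triisopropylsilyl)oxy]phenoxy}phenyl)acrylamide | COc1cc(I)cc(Oc2ccc(/C=C/C(=O)NCCc3c[nH]c4ccc(O)cc34)cc2)c1O[Si](C(C)C)(C(C)C)C(C)C | intermediate
15 | methyl (R)-2,2-dimethyl-1,3-dioxolane-4-carboxylate | COC(=O)[C@H]1COC(C)(C)O1 | starting material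
16 | methyl (R)-2,3-dihydroxypropanoate | COC(=O)[C@H](O)CO | intermediate
17 | methyl (R)-3-[(tert-butyldimethylsilyl)oxy]-2-hydroxypropanoate | COC(=O)[C@H](O)CO[Si](C)(C)C(C)(C)C | intermediate
18 | methyl (S)-3-[(tert-butyldimethylsilyl)oxy]-2-[(3-{2-[(E)-3-(4-{5-iodo-3-methoxy-2-[(triisopropylsilyl)oxy]phenoxy}phenyl)acrylamido]ethyl}-1H-indol-5-yl)oxy]propanoate | COC(=O)[C@H](CO[Si](C)(C)C(C)(C)C)Oc1ccc2[nH]cc(CCNC(=O)/C=C/c3ccc(cc3)Oc3cc(I)cc(OC)c3O[Si](C(C)C)(C(C)C)C(C)C)c2c1 | intermediate
19 | diisobutylaluminium hemiacetal (hydride adduct at the ester carbon of 18) | COC(O[Al](CC(C)C)CC(C)C)[C@H](CO[Si](C)(C)C(C)(C)C)Oc1ccc2[nH]cc(CCNC(=O)/C=C/c3ccc(cc3)Oc3cc(I)cc(OC)c3O[Si](C(C)C)(C(C)C)C(C)C)c2c1 | intermediate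
20 | (E)-N-{2-[5-({(S)-1-[(tert-butyldimethylsilyl)oxy]-3-oxopropan-2-yl}oxy)-1H-indol-3-yl]ethyl}-3-(4-{5-iodo-3-methoxy-2-[(triisopropylsilyl)oxy]phenoxy}phenyl)acrylamide (seco iodo aldehyde) | O=C[C@H](CO[Si](C)(C)C(C)(C)C)Oc1ccc2[nH]cc(CCNC(=O)/C=C/c3ccc(cc3)Oc3cc(I)cc(OC)c3O[Si](C(C)C)(C(C)C)C(C)C)c2c1 | intermediate
21 | arylchromium dichloride of 20 (CrCl2 unit on ring A C1 in place of iodine, trivalent chromium) | O=C[C@H](CO[Si](C)(C)C(C)(C)C)Oc1ccc2[nH]cc(CCNC(=O)/C=C/c3ccc(cc3)Oc3cc([Cr](Cl)Cl)cc(OC)c3O[Si](C(C)C)(C(C)C)C(C)C)c2c1 | intermediate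
22 | (7R,8S)-macrocycle with free C7 hydroxyl, C9 tert-butyldimethylsilyl ether and ring A triisopropylsilyl ether | COc1cc2cc(c1O[Si](C(C)C)(C(C)C)C(C)C)Oc1ccc(cc1)/C=C/C(=O)NCCc1c[nH]c3ccc(cc13)O[C@@H](CO[Si](C)(C)C(C)(C)C)[C@@H]2O | intermediate
23 | CNP0276372.1, (7R,8S) | COc1cc2cc(c1O)Oc1ccc(cc1)/C=C/C(=O)NCCc1c[nH]c3ccc(cc13)O[C@@H](CO)[C@@H]2O | target

**Step count.** Total: 14 steps. Longest linear sequence: 12 steps (steps 1–8 and 11–14).

**Steps most likely to fail**

1. Step 13. The macrocyclic tether may override the Felkin–Anh preference and give weak facial selectivity at C7, and protodeiodination or oligomerisation may compete with ring closure. The fallback sets C7 by ketone reduction instead of by aryl addition. It sets out from 22 as obtained together with its C7 epimer, the (7S,8S)-macrocycle F1. The mixture is oxidised at the benzylic position with MnO2 in CH2Cl2 at room temperature to the macrocyclic C7 ketone F2. F2 is then reduced with Zn(BH4)2 in Et2O–CH2Cl2 at −30 °C, where a zinc chelate between the ketone oxygen and the C8 aryloxy oxygen should expose the carbonyl face on the side of the C8 hydrogen and deliver the 7R carbinol. The sequence comes back to the route at 22.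

2. Step 12. Over-reduction past the aldehyde stage, or erosion of the C8 configuration while the sensitive α-aryloxy aldehyde is handled, may occur. The fallback sets out from 18. LiBH4 in THF at 0 °C reduces the ester completely to the primary alcohol, (R)-2-aryloxy-3-silyloxypropan-1-ol F3 (same spatial arrangement; the descriptor changes only because the ranking of the two CH2O arms changes). Dess–Martin periodinane buffered with NaHCO3 in CH2Cl2 at 0 °C then oxidises F3 under neutral conditions, and the route is rejoined at 20.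

3. Step 11. Displacement at the hindered secondary carbinol by the electron-rich, weakly acidic indol-5-ol may be slow, so that alkylation of the reduced azodicarboxylate, silyl migration within 17 or incomplete inversion compete. The fallback replaces in-situ activation by a preformed leaving group and sets out from 17. Tf2O and 2,6-lutidine in CH2Cl2 at −78 °C give methyl (R)-3-[(tert-butyldimethylsilyl)oxy]-2-(trifluoromethylsulfonyloxy)propanoate F4. The phenoxide of 14 (K2CO3, MeCN, 0 °C) displaces the triflate by SN2 with inversion, and the route is rejoined at 18.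

**Further compounds**

F1 | step 13 | (7S,8S)-macrocycle, C7 epimer of 22 | COc1cc2cc(c1O[Si](C(C)C)(C(C)C)C(C)C)Oc1ccc(cc1)/C=C/C(=O)NCCc1c[nH]c3ccc(cc13)O[C@@H](CO[Si](C)(C)C(C)(C)C)[C@H]2O
F2 | step 13 | (8S)-macrocyclic C7 ketone | COc1cc2cc(c1O[Si](C(C)C)(C(C)C)C(C)C)Oc1ccc(cc1)/C=C/C(=O)NCCc1c[nH]c3ccc(cc13)O[C@@H](CO[Si](C)(C)C(C)(C)C)C2=O
F3 | step 12 | (E)-N-{2-[5-({(R)-1-[(tert-butyldimethylsilyl)oxy]-3-hydroxypropan-2-yl}oxy)-1H-indol-3-yl]ethyl}-3-(4-{5-iodo-3-methoxy-2-[(triisopropylsilyl)oxy]phenoxy}phenyl)acrylamide | OC[C@H](CO[Si](C)(C)C(C)(C)C)Oc1ccc2[nH]cc(CCNC(=O)/C=C/c3ccc(cc3)Oc3cc(I)cc(OC)c3O[Si](C(C)C)(C(C)C)C(C)C)c2c1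
F4 | step 11 | methyl (R)-3-[(tert-butyldimethylsilyl)oxy]-2-(trifluoromethylsulfonyloxy)propanoate | COC(=O)[C@H](OS(=O)(=O)C(F)(F)F)CO[Si](C)(C)C(C)(C)C
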